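**Strategy.** Numbering the ring as in shikimate (C1 carries CO2Me), the cyclohexene is cut into two three-carbon halves: the enoate unit C1=C2–C3 and the unit C6–C5(O)–C4. The key step joins a chiral crotonate-derived sulfonium ylide (nucleophilic at C1 and C3) with a 2-acyloxyacrolein (electrophilic at C6 and C4) by tandem Michael addition/ylide epoxidation. It forms C1–C6 and C3–C4, closes the ring, places oxygen on C3 and C4 as a cis-fused epoxide and funnels the epimerising C5 centre into one configuration. It exploits the γ-oxygenated enoate C1=C2–C3 and the acrolein hidden in C4–C5–C6. Palladium-catalysed opening of the vinyl epoxide by the acid then delivers the C3 ester with retention and leaves only the C4 hydroxyl free.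

Key step: step 6

Assumption: the thiolane enantiomer used is taken to be the one that induces the (1R,5R,6S) epoxide; either enantiomer is made from the corresponding hexane-2,5-diol in the same way.

Step 1
Reactants: 1 (2E)-3-methylpent-2-enoic acid; 2 2,2-dimethyl-1,3-dioxan-5-one
Product: 4 2,2-dimethyl-4H-1,3-dioxin-5-yl (2E)-3-methylpent-2-enoate, via acid chloride 3 (not isolated)
Conditions: 1, (COCl)2, DMF (cat.), CH2Cl2, 0 °C to rt, evaporate; then 2, KN(SiMe3)2, THF, −78 °C, add crude 3, −78 to 0 °C
Reagents that add atoms: none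
Why: Acyl chloride formation with oxalyl chloride/DMF followed by O-acylation of the pre-formed potassium enolate of 2 (hard oxygen terminus, reactive acyl chloride, no amine base that could deconjugate the acyl chloride through a vinylketene) should give the enol ester with the E alkene intact; no stereocentre is formed.

Step 2
Reactants: 4 2,2-dimethyl-4H-1,3-dioxin-5-yl (2E)-3-methylpent-2-enoate
Product: 5 3-oxoprop-1-en-2-yl (2E)-3-methylpent-2-enoate (the 2-acyloxyacrolein)
Conditions: toluene, 110 °C, BHT (cat.); concentrate and use at once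
Reagents that add atoms: none
Why: Thermal retro-hetero-Diels–Alder reaction of the 4H-1,3-dioxin expels acetone and unmasks the 2-acyloxy enal; no stereocentre is formed.

Step 3
Reactants: 6 hexane-2,5-diol (twofold-symmetric isomer, single enantiomer)
Product: 7 hexane-2,5-diyl dimethanesulfonate (twofold-symmetric isomer)
Conditions: MsCl, Et3N, CH2Cl2, 0 °C
Reagents that add atoms: methanesulfonyl chloride CS(Cl)(=O)=O
Why: O-Sulfonylation (mesylation) of both secondary alcohols takes place at oxygen only, so both carbinol centres keep their configuration.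

Step 4
Reactants: 7 hexane-2,5-diyl dimethanesulfonate (twofold-symmetric isomer)
Product: 8 trans-2,5-dimethylthiolane
Conditions: Na2S·9H2O, DMSO, 25 to 40 °C; distil
Reagents that add atoms: sodium sulfide [Na+].[Na+].[S-2]
Why: Double SN2 displacement by sulfide, the second one a 5-exo-tet ring closure, inverts both centres and so turns the twofold-symmetric dimesylate into the trans-thiolane.

Step 5
Reactants: 8 trans-2,5-dimethylthiolane; 9 methyl (2E)-4-bromobut-2-enoate
Product: 10 trans-1-[(2E)-4-methoxy-4-oxobut-2-en-1-yl]-2,5-dimethylthiolan-1-ium bromide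
Conditions: acetone, 25 °C, 48 h; triturate with Et2O
Reagents that add atoms: none
Why: SN2 S-alkylation of the thiolane by the primary allylic bromide gives the sulfonium salt with the E alkene kept; because the twofold-symmetric thiolane has two equivalent sulfur faces, sulfur does not become a stereocentre and one salt results.

Step 6
Reactants: 10 trans-1-[(2E)-4-methoxy-4-oxobut-2-en-1-yl]-2,5-dimethylthiolan-1-ium bromide (as the single enantiomer that gives the (1R,5R,6S) epoxide); 5 3-oxoprop-1-en-2-yl (2E)-3-methylpent-2-enoate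
Product: 13 methyl (1R,5R,6S)-5-{[(2E)-3-methylpent-2-enoyl]oxy}-7-oxabicyclo[4.1.0]hept-2-ene-3-carboxylate, via sulfonium ylide 11 (not isolated), via Michael adduct 12 (not isolated)
Conditions: Cs2CO3, MeCN, −20 to 0 °C, slow addition of 5
Reagents that add atoms: none
Why: Proposed new method: Cs2CO3 converts 10 into the vinylogous ylide 11, whose ester-bearing terminus C1 adds to the unsubstituted β-carbon C6 of enal 5, and proton transfer from the now doubly activated C1–H returns the ylide carbon next to sulfur and frees the α-acyloxy aldehyde (12). The ylide carbon C3 then adds to the aldehyde carbon C4 in a 6-exo-trig closure of the cyclohexene, and the trans-diaxial betaine expels thiolane 8 by 3-exo-tet displacement to give the necessarily cis-fused epoxide. The closest known reaction type is the tandem Michael addition/ylide epoxidation of crotonate-derived sulfonium salts with doubly activated enones, which builds cyclohexene-fused epoxides in the same bond order; the reasoning is that an enal without a β-substituent should be an even better Michael acceptor and its aldehyde a better trap for the ylide. C3 and C4 should be set by the twofold-symmetric thiolanium group, whose methyl groups screen one face of the ylide carbon, while C5 is set dynamically: the α-acyloxy aldehyde in 12 epimerises through its enol under carbonate faster than it cyclises, and the half-chair transition state with the C5 acyloxy group anti (dipole-opposed) to the developing C4 alkoxide is taken, so the epimer mixture should drain into the epoxide with the acyloxy group trans to the epoxide oxygen. The step needs attack through the remote ylide terminus instead of cyclopropanation or direct carbonyl epoxidation at the sulfur-bearing carbon, which the hindered 2,5-dimethylthiolanium group, the soft delocalised ylide and the slow addition of 5 at low temperature should secure.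

Step 7
Reactants: 13 methyl (1R,5R,6S)-5-{[(2E)-3-methylpent-2-enoyl]oxy}-7-oxabicyclo[4.1.0]hept-2-ene-3-carboxylate; 1 (2E)-3-methylpent-2-enoic acid
Product: 14 methyl (3R,4S,5R)-4-hydroxy-3,5-bis{[(2E)-3-methylpent-2-enoyl]oxy}cyclohex-1-ene-1-carboxylate
Conditions: Pd(PPh3)4 (3 mol %), 1 (1.2 equiv), THF, 0 °C to rt, short reaction time, neutral work-up
Reagents that add atoms: none
Why: In this Tsuji–Trost-type opening of the vinyl epoxide, zerovalent palladium ionises the allylic C3–O bond with inversion, acid 1 protonates the C4 alkoxide and its carboxylate attacks the π-allyl terminus C3 remote from the ester and anti to palladium, so the double inversion gives net retention and the new C3 ester should sit cis to the free C4 hydroxyl while C4 and C5 are untouched.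

**Compound list**

1 | (2E)-3-methylpent-2-enoic acid | CC/C(C)=C/C(=O)O | starting material
2 | 2,2-dimethyl-1,3-dioxan-5-one | CC1(C)OCC(=O)CO1 | starting material
3 | (2E)-3-methylpent-2-enoyl chloride | CC/C(C)=C/C(=O)Cl | intermediate
4 | 2,2-dimethyl-4H-1,3-dioxin-5-yl (2E)-3-methylpent-2-enoate | CC/C(C)=C/C(=O)OC1=COC(C)(C)OC1 | intermediate
5 | 3-oxoprop-1-en-2-yl (2E)-3-methylpent-2-enoate | CC/C(C)=C/C(=O)OC(=C)C=O | intermediate
6 | hexane-2,5-diol (twofold-symmetric isomer, single enantiomer; hand of 6–8 and 10–12 not drawn) | CC(O)CCC(C)O | starting material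
7 | hexane-2,5-diyl dimethanesulfonate (twofold-symmetric isomer) | CC(OS(C)(=O)=O)CCC(C)OS(C)(=O)=O | intermediate
8 | trans-2,5-dimethylthiolane | CC1CCC(C)S1 | intermediate
9 | methyl (2E)-4-bromobut-2-enoate | COC(=O)/C=C/CBr | starting material
10 | trans-1-[(2E)-4-methoxy-4-oxobut-2-en-1-yl]-2,5-dimethylthiolan-1-ium bromide | CC1CCC(C)[S+]1C/C=C/C(=O)OC.[Br-] | intermediate
11 | (trans-2,5-dimethylthiolan-1-ium-1-yl)[(1E)-3-methoxy-3-oxoprop-1-en-1-yl]methanide (sulfonium ylide) | CC1CCC(C)[S+]1[CH-]/C=C/C(=O)OC | intermediate
12 | methyl 4-(trans-2,5-dimethylthiolan-1-ium-1-yl)-2-{2-[(2E)-3-methylpent-2-enoyloxy]-3-oxopropyl}but-2-enoate 4-ylide (Michael adduct; both epimers at the acyloxy carbon, in equilibrium) | CC1CCC(C)[S+]1[CH-]/C=C(/C(=O)OC)CC(OC(=O)/C=C(\C)CC)C=O | intermediate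
13 | methyl (1R,5R,6S)-5-{[(2E)-3-methylpent-2-enoyl]oxy}-7-oxabicyclo[4.1.0]hept-2-ene-3-carboxylate | COC(=O)C1=C[C@H]2O[C@H]2[C@H](OC(=O)/C=C(\C)CC)C1 | intermediate
14 | methyl (3R,4S,5R)-4-hydroxy-3,5-bis{[(2E)-3-methylpent-2-enoyl]oxy}cyclohex-1-ene-1-carboxylate | CC/C(C)=C/C(=O)O[C@@H]1C=C(C(=O)OC)C[C@@H](OC(=O)/C=C(\C)CC)[C@@H]1O | target

**Step count.** Total: 7 steps. Longest linear sequence: 5 steps (steps 3, 4, 5, 6, 7).

**Steps most likely to fail**

1. Step 6. The ylide may react through its sulfur-bearing carbon (cyclopropanation of the enal or direct epoxidation of the aldehyde), or the selection of the ylide face and of the C5 epimer may be poor. The fallback uses known chemistry, sets out from 5 and 9 and comes back at 13. Bromide 9 is quaternised with PPh3 (toluene, 25 °C) to [(2E)-4-methoxy-4-oxobut-2-en-1-yl]triphenylphosphonium bromide F1. F1 and 5 with K2CO3 in CH2Cl2/H2O should undergo the known Michael addition/intramolecular Wittig annulation of crotonate-derived phosphorus ylides with enals. This forms the same two ring bonds (C3–C4 as an alkene) and gives racemic methyl 5-{[(2E)-3-methylpent-2-enoyl]oxy}cyclohexa-1,3-diene-1-carboxylate F2. Jacobsen epoxidation of the cis-disubstituted C3=C4 alkene follows, with a chiral (salen)MnCl complex (trivalent manganese) and buffered NaOCl in CH2Cl2 at 0 °C, run as a kinetic resolution to about half conversion. The catalyst enantiomer is chosen so that the (5R)-diene is epoxidised anti to its acyloxy group, which gives 13; the unreacted (5S)-diene is removed by chromatography.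

2. Step 7. Configuration at C3 may be lost through exchange of palladium on the π-allyl intermediate, the intermediate may eliminate towards an arene, or the acyl group may migrate between O3 and O4. The fallback sets out from 13 and comes back at 14. MgBr2·OEt2 (Et2O, −20 °C) opens 13 at the allylic C3 with inversion to methyl (3S,4S,5R)-3-bromo-4-hydroxy-5-{[(2E)-3-methylpent-2-enoyl]oxy}cyclohex-1-ene-1-carboxylate F3. The C4 hydroxyl is silylated (Et3SiCl, imidazole, CH2Cl2) to methyl (3S,4S,5R)-3-bromo-5-{[(2E)-3-methylpent-2-enoyl]oxy}-4-(triethylsilyloxy)cyclohex-1-ene-1-carboxylate F4. SN2 displacement of the allylic bromide by the caesium salt of 1 (1, Cs2CO3, DMF, 25 °C) inverts C3 a second time to methyl (3R,4S,5R)-3,5-bis{[(2E)-3-methylpent-2-enoyl]oxy}-4-(triethylsilyloxy)cyclohex-1-ene-1-carboxylate F5. HF·pyridine in THF then removes the silyl group to give 14.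

3. Step 1. The enolate may be acylated at carbon, or the acyl chloride may lose alkene position and geometry through a vinylketene. The fallback sets out from 2 and comes back at 13. Ketone 2 is silylated (iPr3SiOTf, Et3N, CH2Cl2) to 2,2-dimethyl-5-[(triisopropylsilyl)oxy]-4H-1,3-dioxine F6. Thermolysis in toluene at 110 °C gives 2-[(triisopropylsilyl)oxy]prop-2-enal F7. F7 is annulated with 10 (the enantiomer that gives F8) under the conditions of step 6 to methyl (1R,5R,6R)-5-[(triisopropylsilyl)oxy]-7-oxabicyclo[4.1.0]hept-2-ene-3-carboxylate F8. HF·pyridine frees methyl (1R,5R,6S)-5-hydroxy-7-oxabicyclo[4.1.0]hept-2-ene-3-carboxylate F9. Steglich esterification of its single hydroxyl with 1 (EDC·HCl, DMAP, CH2Cl2, 0 °C) gives 13.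

**Further compounds**

F1 | step 6 | [(2E)-4-methoxy-4-oxobut-2-en-1-yl]triphenylphosphonium bromide | COC(=O)/C=C/C[P+](c1ccccc1)(c1ccccc1)c1ccccc1.[Br-]
F2 | step 6 | methyl 5-{[(2E)-3-methylpent-2-enoyl]oxy}cyclohexa-1,3-diene-1-carboxylate (racemic) | COC(=O)C1=CC=CC(OC(=O)/C=C(\C)CC)C1
F3 | step 7 | methyl (3S,4S,5R)-3-bromo-4-hydroxy-5-{[(2E)-3-methylpent-2-enoyl]oxy}cyclohex-1-ene-1-carboxylate | Br[C@H]1C=C(C(=O)OC)C[C@@H](OC(=O)/C=C(\C)CC)[C@@H]1O
F4 | step 7 | methyl (3S,4S,5R)-3-bromo-5-{[(2E)-3-methylpent-2-enoyl]oxy}-4-(triethylsilyloxy)cyclohex-1-ene-1-carboxylate | Br[C@H]1C=C(C(=O)OC)C[C@@H](OC(=O)/C=C(\C)CC)[C@@H]1O[Si](CC)(CC)CC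
F5 | step 7 | methyl (3R,4S,5R)-3,5-bis{[(2E)-3-methylpent-2-enoyl]oxy}-4-(triethylsilyloxy)cyclohex-1-ene-1-carboxylate | CC/C(C)=C/C(=O)O[C@@H]1C=C(C(=O)OC)C[C@@H](OC(=O)/C=C(\C)CC)[C@@H]1O[Si](CC)(CC)CC
F6 | step 1 | 2,2-dimethyl-5-[(triisopropylsilyl)oxy]-4H-1,3-dioxine | CC(C)[Si](OC1=COC(C)(C)OC1)(C(C)C)C(C)C
F7 | step 1 | 2-[(triisopropylsilyl)oxy]prop-2-enal | CC(C)[Si](OC(=C)C=O)(C(C)C)C(C)C
F8 | step 1 | methyl (1R,5R,6R)-5-[(triisopropylsilyl)oxy]-7-oxabicyclo[4.1.0]hept-2-ene-3-carboxylate | COC(=O)C1=C[C@H]2O[C@H]2[C@H](O[Si](C(C)C)(C(C)C)C(C)C)C1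
F9 | step 1 | methyl (1R,5R,6S)-5-hydroxy-7-oxabicyclo[4.1.0]hept-2-ene-3-carboxylate | COC(=O)C1=C[C@H]2O[C@H]2[C@H](O)C1
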